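**Plan**

- Retrosynthesis: the O7 silyl ether and the C4 ketone of the target flavanone are unmasked last; pyran ring C is then cut at O1–C2 and C3–C4, giving 4-methoxystyrene and a ring A alkoxy o-quinone methide, traced back to a salicylaldehyde dimethyl acetal.
- Enabling feature: ring C carries phenol oxygen O1 on C8a and benzylic C4 on C4a, so O1–C8a–C4a–C4 is a latent o-quinone methide heterodiene and C2–C3, with the 4-methoxyphenyl on C2, is the styrene partner; a methoxy group on the methide carbon keeps C4 at the ketone oxidation level.
- Forward, ring A: 2,4-dihydroxybenzaldehyde is prenylated at C3 and C5 (flavanone C8 and C6) by two rounds of O4-(1,1-dimethylpropargyl)ation, semihydrogenation and aromatic Claisen rearrangement; O4 is then silylated and the aldehyde converted into its dimethyl acetal.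
- Forward, ring C: a chiral phosphoric acid ionises the acetal and ring C closes by [4+2] cycloaddition with 4-methoxystyrene; hydrolysis of the C4 methyl ether, oxidation and desilylation give the flavanone.
- Stereochemistry: the only stereocentre of the target, C2 (S), is set in the cycloaddition by the chiral phosphate; the C4 centre formed with it is erased on oxidation.

Key step: step 7

Assumption: the sense of induction of the chiral acid on this untested substrate cannot be assigned in advance; the enantiomer that delivers the (2S) series is meant, and the first experiment settles the choice.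

**Route**

Step 1
Reactants: 1 2,4-dihydroxybenzaldehyde; 2 3-chloro-3-methylbut-1-yne
Product: 3 2-hydroxy-4-[(2-methylbut-3-yn-2-yl)oxy]benzaldehyde
Conditions: K2CO3, KI (cat.), CuI (cat.), acetone, 55 °C
Reagents that add atoms: none
Why: Copper-catalysed O-propargylation (Williamson-type etherification through a copper acetylide) should occur only at O4, because the C2 hydroxyl is hydrogen-bonded to the formyl group and is the less acidic and less nucleophilic phenol.

Step 2
Reactants: 3 2-hydroxy-4-[(2-methylbut-3-yn-2-yl)oxy]benzaldehyde
Product: 5 2,4-dihydroxy-3-(3-methylbut-2-en-1-yl)benzaldehyde, via allyl ether 4 (not isolated)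
Conditions: H2 (1 atm), Pd/CaCO3 poisoned with Pb(OAc)2, quinoline, o-xylene, rt; filtered through Celite under N2; filtrate heated at 140 °C
Reagents that add atoms: none
Why: Lindlar-type semihydrogenation stops at the terminal alkene, and on heating the aryl 1,1-dimethylallyl ether 4 undergoes aromatic Claisen rearrangement with allylic inversion, which should place a linear prenyl group mainly at C3 between the two oxygens, as is usual for 4-O-allyl ethers of chelated 2,4-dihydroxyaryl carbonyl compounds; a minor C5 isomer is removed by chromatography.

Step 3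
Reactants: 5 2,4-dihydroxy-3-(3-methylbut-2-en-1-yl)benzaldehyde; 2 3-chloro-3-methylbut-1-yne
Product: 6 2-hydroxy-3-(3-methylbut-2-en-1-yl)-4-[(2-methylbut-3-yn-2-yl)oxy]benzaldehyde
Conditions: K2CO3, KI (cat.), CuI (cat.), acetone, 55 °C
Reagents that add atoms: none
Why: The same copper-catalysed O-propargylation as in step 1 applies, since O4 is again the only phenol outside the chelate and one ortho prenyl group should not block ether formation.

Step 4
Reactants: 6 2-hydroxy-3-(3-methylbut-2-en-1-yl)-4-[(2-methylbut-3-yn-2-yl)oxy]benzaldehyde
Product: 8 2,4-dihydroxy-3,5-bis(3-methylbut-2-en-1-yl)benzaldehyde, via allyl ether 7 (not isolated)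
Conditions: H2 (1 atm), Pd/CaCO3 poisoned with Pb(OAc)2, quinoline, o-xylene, rt; filtered through Celite under N2; filtrate heated at 140 °C
Reagents that add atoms: none
Why: Semihydrogenation over the poisoned palladium catalyst leaves the trisubstituted prenyl alkene untouched, and the aromatic Claisen rearrangement of ether 7 can end productively only at C5, the one free ortho position, because migration to the substituted C3 is reversible.

Step 5
Reactants: 8 2,4-dihydroxy-3,5-bis(3-methylbut-2-en-1-yl)benzaldehyde
Product: 9 4-[(tert-butyldimethylsilyl)oxy]-2-hydroxy-3,5-bis(3-methylbut-2-en-1-yl)benzaldehyde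
Conditions: TBSCl (1.1 equiv), imidazole, DMF, 0 °C to rt
Reagents that add atoms: tert-butyldimethylsilyl chloride, CC(C)(C)[Si](C)(C)Cl
Why: Phenol silylation should be selective for O4 because the O2 hydroxyl is held in the intramolecular hydrogen bond to the aldehyde; the silyl ether later stops the para oxygen from forming a para-quinone methide in the key step.

Step 6
Reactants: 9 4-[(tert-butyldimethylsilyl)oxy]-2-hydroxy-3,5-bis(3-methylbut-2-en-1-yl)benzaldehyde
Product: 10 3-[(tert-butyldimethylsilyl)oxy]-6-(dimethoxymethyl)-2,4-bis(3-methylbut-2-en-1-yl)phenol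
Conditions: HC(OMe)3, MeOH, PPTS (5 mol%), rt; Et3N, concentrate, short plug of basic Al2O3; used without further purification
Reagents that add atoms: trimethyl orthoformate, COC(OC)OC; methanol, CO
Why: Acid-catalysed acetalisation with trimethyl orthoformate as water scavenger is standard for salicylaldehydes, and the mild acid, amine quench and alumina filtration allow for the lability of this electron-rich 2-hydroxybenzaldehyde acetal and remove achiral acid before the next step.

Step 7
Reactants: 10 3-[(tert-butyldimethylsilyl)oxy]-6-(dimethoxymethyl)-2,4-bis(3-methylbut-2-en-1-yl)phenol; 11 4-methoxystyrene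
Product: 13 (2S,4S)-7-[(tert-butyldimethylsilyl)oxy]-4-methoxy-2-(4-methoxyphenyl)-6,8-bis(3-methylbut-2-en-1-yl)chromane, via alkoxy o-quinone methide 12 (not isolated)
Conditions: TRIP [3,3'-bis(2,4,6-triisopropylphenyl)-1,1'-binaphthyl-2,2'-diyl hydrogen phosphate] (10 mol%, enantiomer chosen for 2S), 11 (3 equiv), 5 Å MS, toluene, −30 °C
Reagents that add atoms: none
Why: Proposed new method: the phosphoric acid protonates a methoxy group of 10, methanol is lost to the sieves, and the resulting O-methyl oxocarbenium ion (the O-protonated form of (E)-alkoxy o-quinone methide 12) stays hydrogen-bonded and ion-paired to the chiral phosphate while the CH2 terminus of 11 attacks the methide carbon (future C4) and phenol oxygen O1 collapses on the developing 4-methoxybenzylic cation (future C2) in a strongly asynchronous inverse-electron-demand [4+2] cycloaddition. The closest known reaction types are the achiral acid-promoted coupling of salicylaldehyde dimethyl acetals (or salicylaldehyde plus orthoformate) with styrenes to 4-methoxyflavans and the [4+2] reactions of o-quinone methides catalysed by chiral BINOL-derived phosphoric-type acids, including intramolecular cases of alkoxy o-quinone methides generated from salicylaldehydes; the intermolecular enantioselective reaction of such a methide with a simple styrene has not been shown. The one new ring, pyran ring C, closes by the cycloaddition itself with formation of C3–C4 and O1–C2 (in the stepwise limit, a six-membered closure by capture of the benzylic cation by O1). C2 is set by the chiral phosphate, whose 3,3'-aryl groups shield one face of the bound heterodiene so that the styrene approaches from the other, and C4 follows from the endo arrangement of the aryl group relative to the (E)-methide, which gives the 2,4-cis adduct. The step needs regioselectivity, fixed by the polarity of the two partners, chemoselectivity for the styrene over the two prenyl alkenes, secured by the higher nucleophilicity and the excess of 11, and suppression of a para-quinone methide, secured by the silyl ether on the para oxygen (future O7); the weak acid and low temperature spare the prenyl groups and limit styrene oligomerisation. Because C4 is erased later, what must hold is that every diastereomer carried on has the (2S) configuration, so a trans isomer would be separated here and kept only if shown to share that configuration.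

Step 8
Reactants: 13 (2S,4S)-7-[(tert-butyldimethylsilyl)oxy]-4-methoxy-2-(4-methoxyphenyl)-6,8-bis(3-methylbut-2-en-1-yl)chromane
Product: 14 (2S)-7-[(tert-butyldimethylsilyl)oxy]-2-(4-methoxyphenyl)-6,8-bis(3-methylbut-2-en-1-yl)chroman-4-ol (both C4 epimers)
Conditions: HCl (0.1 M aq.), THF/H2O (2:1), 0 °C to rt
Reagents that add atoms: water, O
Why: SN1 solvolysis of a benzylic ether should proceed in dilute acid because the C4 cation is stabilised by ring oxygen O1 (ortho) and the silyloxy group (para), and the large excess of water should capture it faster than it loses a C3 proton; C2 is not part of the cation and should keep its configuration, and the C4 epimer mixture is of no consequence.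

Step 9
Reactants: 14 (2S)-7-[(tert-butyldimethylsilyl)oxy]-2-(4-methoxyphenyl)-6,8-bis(3-methylbut-2-en-1-yl)chroman-4-ol (both C4 epimers)
Product: 15 (2S)-7-[(tert-butyldimethylsilyl)oxy]-2-(4-methoxyphenyl)-6,8-bis(3-methylbut-2-en-1-yl)chroman-4-one
Conditions: n-Pr4N[RuO4] (5 mol%), NMO, 4 Å MS, CH2Cl2, rt
Reagents that add atoms: none
Why: Ley–Griffith oxidation of a secondary benzylic alcohol is neutral and non-enolising, tolerates the prenyl alkenes and the aryl silyl ether, converges both C4 epimers on one ketone and leaves C2 untouched.

Step 10
Reactants: 15 (2S)-7-[(tert-butyldimethylsilyl)oxy]-2-(4-methoxyphenyl)-6,8-bis(3-methylbut-2-en-1-yl)chroman-4-one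
Product: 16 (2S)-7-hydroxy-2-(4-methoxyphenyl)-6,8-bis(3-methylbut-2-en-1-yl)chroman-4-one (the target flavanone)
Conditions: Bu4NF, AcOH (1:1), THF, 0 °C
Reagents that add atoms: none
Why: Fluoride desilylation of an aryl silyl ether para to the carbonyl group (a vinylogous silyl ester) should be fast even for the hindered group, and the acetic acid buffer protonates the phenoxide at once, which avoids base-induced ring opening to the chalcone, the pathway by which flavanones racemise at C2.

**Compound list**

1 | 2,4-dihydroxybenzaldehyde | O=Cc1ccc(O)cc1O | starting material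
2 | 3-chloro-3-methylbut-1-yne | CC(C)(Cl)C#C | starting material
3 | 2-hydroxy-4-[(2-methylbut-3-yn-2-yl)oxy]benzaldehyde | O=Cc1ccc(OC(C)(C)C#C)cc1O | intermediate
4 | 2-hydroxy-4-[(2-methylbut-3-en-2-yl)oxy]benzaldehyde (formed in the flask in step 2) | O=Cc1ccc(OC(C)(C)C=C)cc1O | intermediate
5 | 2,4-dihydroxy-3-(3-methylbut-2-en-1-yl)benzaldehyde | O=Cc1ccc(O)c(CC=C(C)C)c1O | intermediate
6 | 2-hydroxy-3-(3-methylbut-2-en-1-yl)-4-[(2-methylbut-3-yn-2-yl)oxy]benzaldehyde | O=Cc1ccc(OC(C)(C)C#C)c(CC=C(C)C)c1O | intermediate
7 | 2-hydroxy-3-(3-methylbut-2-en-1-yl)-4-[(2-methylbut-3-en-2-yl)oxy]benzaldehyde (formed in the flask in step 4) | O=Cc1ccc(OC(C)(C)C=C)c(CC=C(C)C)c1O | intermediate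
8 | 2,4-dihydroxy-3,5-bis(3-methylbut-2-en-1-yl)benzaldehyde | O=Cc1cc(CC=C(C)C)c(O)c(CC=C(C)C)c1O | intermediate
9 | 4-[(tert-butyldimethylsilyl)oxy]-2-hydroxy-3,5-bis(3-methylbut-2-en-1-yl)benzaldehyde | O=Cc1cc(CC=C(C)C)c(O[Si](C)(C)C(C)(C)C)c(CC=C(C)C)c1O | intermediate
10 | 3-[(tert-butyldimethylsilyl)oxy]-6-(dimethoxymethyl)-2,4-bis(3-methylbut-2-en-1-yl)phenol | COC(OC)c1cc(CC=C(C)C)c(O[Si](C)(C)C(C)(C)C)c(CC=C(C)C)c1O | intermediate
11 | 4-methoxystyrene | C=Cc1ccc(OC)cc1 | starting material
12 | (6E)-3-[(tert-butyldimethylsilyl)oxy]-6-(methoxymethylidene)-2,4-bis(3-methylbut-2-en-1-yl)cyclohexa-2,4-dien-1-one (formed in the flask in step 7, present as its O-protonated ion pair with the phosphate) | CO/C=C1\C=C(CC=C(C)C)C(O[Si](C)(C)C(C)(C)C)=C(CC=C(C)C)C1=O | intermediate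
13 | (2S,4S)-7-[(tert-butyldimethylsilyl)oxy]-4-methoxy-2-(4-methoxyphenyl)-6,8-bis(3-methylbut-2-en-1-yl)chromane (2,4-cis) | CO[C@H]1C[C@@H](c2ccc(OC)cc2)Oc2c(CC=C(C)C)c(O[Si](C)(C)C(C)(C)C)c(CC=C(C)C)cc21 | intermediate
14 | (2S)-7-[(tert-butyldimethylsilyl)oxy]-2-(4-methoxyphenyl)-6,8-bis(3-methylbut-2-en-1-yl)chroman-4-ol (both C4 epimers, C4 left undefined) | OC1C[C@@H](c2ccc(OC)cc2)Oc2c(CC=C(C)C)c(O[Si](C)(C)C(C)(C)C)c(CC=C(C)C)cc21 | intermediate
15 | (2S)-7-[(tert-butyldimethylsilyl)oxy]-2-(4-methoxyphenyl)-6,8-bis(3-methylbut-2-en-1-yl)chroman-4-one | COc1ccc([C@@H]2CC(=O)c3cc(CC=C(C)C)c(O[Si](C)(C)C(C)(C)C)c(CC=C(C)C)c3O2)cc1 | intermediate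
16 | (2S)-7-hydroxy-2-(4-methoxyphenyl)-6,8-bis(3-methylbut-2-en-1-yl)chroman-4-one (the target flavanone) | COc1ccc([C@@H]2CC(=O)c3cc(CC=C(C)C)c(O)c(CC=C(C)C)c3O2)cc1 | target

**Totals**

Total step count: 10. Longest linear sequence: 10 steps (1 to 16); compounds 2 and 11 and all reagents are commercial.

**Steps most likely to fail**

Step 7 (new method). The chiral ion pair may be too loose, or an achiral background pathway may compete, so that facial discrimination at the methide is poor; reversible ionisation of the adduct could also erode selectivity. The fallback uses known chemistry and sets out from 10. Cycloaddition with 11 under an achiral Lewis acid (Sc(OTf)3, CH2Cl2, 0 °C) should give the racemic 7-[(tert-butyldimethylsilyl)oxy]-4-methoxy-2-(4-methoxyphenyl)-6,8-bis(3-methylbut-2-en-1-yl)chromane F1 as a cis/trans mixture. Hydrolysis as in step 8 should give the racemic 7-[(tert-butyldimethylsilyl)oxy]-2-(4-methoxyphenyl)-6,8-bis(3-methylbut-2-en-1-yl)chroman-4-ol F2, and oxidation as in step 9 the racemic 7-[(tert-butyldimethylsilyl)oxy]-2-(4-methoxyphenyl)-6,8-bis(3-methylbut-2-en-1-yl)chroman-4-one F3. Kinetic resolution of F3 by asymmetric transfer hydrogenation (RuCl(p-cymene)[(R,R)-TsDPEN], HCO2H/Et3N, stopped near half conversion) is expected, by analogy with aryl alkyl ketones, to reduce the (2R)-ketone faster. This would give the (2R,4R)-7-[(tert-butyldimethylsilyl)oxy]-2-(4-methoxyphenyl)-6,8-bis(3-methylbut-2-en-1-yl)chroman-4-ol F4 and leave the (2S)-ketone, which is separated by chromatography; the route is rejoined at 15, at the cost of at most half of the material.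

Step 8. The C4 cation may lose a C3 proton to give the flav-3-ene instead of being captured by water, or the acid may open ring C at O1–C2 and scramble C2. The fallback sets out from 13 and avoids the free cation and the alcohol altogether: oxidative cleavage of the benzylic methyl ether with DDQ in CH2Cl2/pH 7 buffer (hydride abstraction at C4, then hydrolysis of the oxocarbenium ion) should give the ketone directly, rejoining the route at 15. C4–H should be the preferred site because it is alpha to the methoxy group and sits on the ring carrying an ortho and a para oxygen, which makes it more hydridic than the C2–H next to the 4-methoxyphenyl group or the prenyl methylene groups. This detour makes no new compound (F0).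

Step 6. The silyl ether, which is para to the formyl group, may be lost by acid methanolysis, or the acetal may revert to the aldehyde on concentration. The fallback sets out from 9 and does not isolate the acetal: 9, trimethyl orthoformate and 11 are combined with the chiral acid of step 7 and molecular sieves in one flask, so that 10 is generated and consumed in situ, as in the known three-component coupling of salicylaldehydes, orthoformate and styrenes. The route is rejoined at 13, and this detour makes no new compound (F0).

**Further compounds**

F1 | step 7 | racemic 7-[(tert-butyldimethylsilyl)oxy]-4-methoxy-2-(4-methoxyphenyl)-6,8-bis(3-methylbut-2-en-1-yl)chromane (cis/trans mixture) | COC1CC(c2ccc(OC)cc2)Oc2c(CC=C(C)C)c(O[Si](C)(C)C(C)(C)C)c(CC=C(C)C)cc21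
F2 | step 7 | racemic 7-[(tert-butyldimethylsilyl)oxy]-2-(4-methoxyphenyl)-6,8-bis(3-methylbut-2-en-1-yl)chroman-4-ol (C4 epimers) | OC1CC(c2ccc(OC)cc2)Oc2c(CC=C(C)C)c(O[Si](C)(C)C(C)(C)C)c(CC=C(C)C)cc21
F3 | step 7 | racemic 7-[(tert-butyldimethylsilyl)oxy]-2-(4-methoxyphenyl)-6,8-bis(3-methylbut-2-en-1-yl)chroman-4-one | COc1ccc(C2CC(=O)c3cc(CC=C(C)C)c(O[Si](C)(C)C(C)(C)C)c(CC=C(C)C)c3O2)cc1
F4 | step 7 | (2R,4R)-7-[(tert-butyldimethylsilyl)oxy]-2-(4-methoxyphenyl)-6,8-bis(3-methylbut-2-en-1-yl)chroman-4-ol | O[C@@H]1C[C@H](c2ccc(OC)cc2)Oc2c(CC=C(C)C)c(O[Si](C)(C)C(C)(C)C)c(CC=C(C)C)cc21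
F0 | step 8 | none | none
F0 | step 6 | none | none
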